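You are comparing two clocks: the incoming ligand dies faster than the complex with one exchanged slides into its isomer. Three flasks differ in when the exchange happens, and the slide then has different lengths of time to work.

| flask | starting complex | incoming ligand | time | remark |
|---|---|---|---|---|
| Saturday's | 20 mM (fed, over 25 min) | 14.0 mM | 30 min | all else is in the flask from the start; the feed brings no volume worth counting |
| Friday's | 20 mM | 14.0 mM (fed, over 25 min) | 30 min | all else is in the flask from the start; the feed brings no volume worth counting |
| Wednesday's | 20 mM | 14.0 mM | 30 min | everything together at the start |

- the flask that comes out highest in share of complex with one exchanged in complex with one exchanged plus complex with two exchanged, or "all alike" when all lie within 1.5 percentage points (Saturday's / Friday's / Wednesday's / all alike)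
- share of complex with one exchanged in complex with one exchanged plus complex with two exchanged at the end, Saturday's
- share of complex with one exchanged in complex with one exchanged plus complex with two exchanged at the end, Friday's
- share of complex with one exchanged in complex with one exchanged plus complex with two exchanged at the end, Wednesday's

    starting complex + incoming ligand → leaving ligand + complex with one exchanged (k1 = 13 L mol⁻¹ min⁻¹)
    complex with one exchanged + incoming ligand → leaving ligand + complex with two exchanged (k2 = 24 L mol⁻¹ min⁻¹)
    complex with two exchanged + incoming ligand → leaving ligand + complex with three exchanged (k3 = 23 L mol⁻¹ min⁻¹)
    incoming ligand → decomposed reagent (k4 = 0.15 min⁻¹)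
    incoming ligand → decomposition product (k5 = 1.1 × 10⁻⁴ min⁻¹)
    complex with one exchanged ⇌ isomer of the product (K6 = 5.7, k6 = 0.031 min⁻¹)

Take Wednesday's at its start. A molecule of incoming ligand has two ways to go, each with its own rate per minute:

exchange: 13 L mol⁻¹ min⁻¹ × c(starting complex) = 0.260 min⁻¹
decomposition: 0.15 min⁻¹

Exchange leads by a factor of 1.7. What slows it is the loss of ligand by both ways at once. With c(starting complex) counted as constant, a pseudo-first-order view, the exchange rate falls by a factor e in each interval of

τ = inverse of (0.260 min⁻¹ + 0.15 min⁻¹) = 2.44 min

That is far shorter than the slide's own time of 32.3 min, and the way back is slower still, at 0.00544 min⁻¹. So as an estimate I take the complex with one exchanged in Wednesday's as born on average at τ, then draining for the rest of the run.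

Call this the keep factor: of the complex with one exchanged that step two did not take, the share not yet turned to isomer at the end. I reckon it as exp(−0.031 min⁻¹ × age), where age is the end time less the mean birth time, and I leave the way back out.

Wednesday's: age = 30 min − τ, keep factor 42.6%
Friday's: mean birth at mid-feed plus τ, keep factor 62.7%

I therefore put Friday's above Wednesday's, with a keep factor larger by a factor of 1.47. Saturday's I leave unreckoned.

The forecast named Friday's, with 60% for Saturday's, 67% for Friday's and 53% for Wednesday's, holding that the drain “hurts most when it forms early”.

The flasks give 64.1% for Saturday's, 69.6% for Friday's and 57.8% for Wednesday's, so Friday's comes out highest.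

Take the passing to the isomer away, both ways, and the gap between Friday's and Wednesday's shrinks from 12 percentage points to 0.14 points, the largest single effect on it. The keep factor can be read at the end as complex with one exchanged over that plus isomer: 61.2% in Friday's and 45.2% in Wednesday's. In the neighbour of Wednesday's with 12 mM of starting complex, τ becomes 3.27 min, the factor 43.7%, and the reading 45.6%.

All constants belong to no real substance; the result is computed.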